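Start with the first readings.

| setting | Monday's | Friday's | flask |
|---|---|---|---|
| substrate | 1.5 M | 0.75 M | 1.5 M |
| reagent | 0.79 M | 1.58 M | 1.58 M |
| remark | run made earlier | run made earlier |  |
| time |  |  | 15 d |

| run | time / d | target / % |
|---|---|---|
| Monday's | 0.167 | 21.8 |
| Monday's | 0.417 | 22.5 |
| Monday's | 1.04 | 16.1 |
| Monday's | 3.00 | 8.0 |
| Monday's | 8.00 | 6.3 |
| Monday's | 20.0 | 5.1 |
| Friday's | 0.167 | 41.6 |
| Friday's | 0.625 | 40.9 |
| Friday's | 1.67 | 25.0 |
| Friday's | 6.00 | 11.2 |
| Friday's | 20.0 | 10.9 |

(readings scatter by 0.5 percentage points)

- what was read earlier has a scatter of 0.5 percentage points, one standard deviation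

* time, not beyond 15 d, at which the flask holds most target
* the amount of target, in percent of the substrate charged, at that time

In both runs the first reading, at 0.167 d, already stands near the highest one, so the rise of target has to be read from that single point. A rate equal to a constant times substrate times reagent integrates in closed form: with x the target formed, and cA and cB the charges, the constant times the time times (cB − cA) equals ln[(cB − x)·cA / ((cA − x)·cB)]. Monday's 0.327 M gives 2.43 L mol⁻¹ d⁻¹, and Friday's 0.312 M gives 2.29 L mol⁻¹ d⁻¹. Their mean, 2.36 L mol⁻¹ d⁻¹, is the filling constant, the forward constant that brings a charge to a given amount of target as if nothing ran back.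

The forecast sets the top at 0.3 d with 36.5%, holding that “the maximum should sit on the early plateau”. Through the filling constant, that amount of target, 0.547 M, takes the flask 0.152 d. This own reckoning therefore places the top soon after that time, earlier than the forecast does.

The flask reaches its top at 0.236 d, with 36.1%.

    substrate + reagent ⇌ target + released group (K = 0.490, k = 0.140 L mol⁻¹ h⁻¹)
    target ⇌ isomer of the product (K = 7.50, k = 0.0370 h⁻¹)

Filling to that amount takes 0.149 d, so the top comes after 1.58 filling times. With half the substrate, which is Friday's charge, the top stands at 0.292 d; counting the same number of filling times back from it gives 0.185 d, and in that time the filling constant brings Friday's charge to an estimated 45.4% of the substrate charged, more than Friday's first reading of 41.6%. At 0.121 d the flask makes target 4.25 times faster than it uses it up, each step taken net, while target and isomer of the product relax with a half-life of 0.689 d, short against 15 d. At 15.0 d the flask holds 60.7% as isomer of the product and 8.12% as target.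

All runs are simulated on assumed constants; scatter was added.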